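## The problem

CNP0347302.1 is a ten-membered carbocycle, numbered C1H=C10(C14H2OAc)–C9H2–C8H(O-acyl)–C7H–C6H(O)–C5H2–C4H(CH3)–C3H=C2H–C1, trans-fused at C6–C7 to an α-methylene-γ-butyrolactone, C7–C11(=C13H2)–C12(=O)–O–C6. The ring holds a ring-cis,cis 1,3-diene, C10=C1–C2=C3 (1(10)E,2Z by the sequence rule), and ten-membered rings are the least willing carbocycles to close end to end, the more so when two cis alkenes must emerge conjugated. Four ring stereocentres must be set: the contiguous all-syn triad C6 (O), C7 (CH2C=O), C8 (O) and the isolated allylic methyl centre C4; a fifth, quaternary, lies in the (S)-2,3-dihydroxy-2-methylpropanoate on O8. C6 can direct C7 across a flat butenolide, but C7 biases C8 only weakly, C4 is insulated from the triad by C5, and the side-chain centre is remote, so C8 needs catalyst control and C4 and the acid are best bought. The α-methylene lactone (conjugate acceptor, sensitive to radicals and bases), the primary acetate allylic to the diene (ionisable, labile to palladium and alkoxides), the ester of a free 1,2-diol (acyl migration) and a free O8 (as well placed as O6 to lactonise on C12) must appear late and under mild, non-basic conditions. The enabling feature is that C10, C1, C2 and C3 are the retron of a cyclobutene ring opening: a C3–C10 bond turns the ten-membered ring into an eight-membered ring (C3 to C10 through C4–C9) fused along C3–C10 to a cyclobutene (C3, C2, C1, C10), in which C10 is quaternary and already carries C14, and orbital symmetry ties both alkene geometries to that ring fusion.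

## Retrosynthesis

**End game (30 ⇒ 29 ⇒ 26 + 27; 26 ⇒ 25 ⇒ 24).** The acetal C–O bonds of the side-chain diol are cut first (29), then the O8–acyl bond (alcohol 26, acid 27), the O14–acetyl bond (diol 25) and both O–Si bonds (24). The diol ester and the dienylic acetate are the most fragile groups, so they come last. Acetylating C14 before esterifying O8 leaves one free hydroxyl at each acylation. The forward steps must distinguish a primary allylic from a hindered secondary hydroxyl and must stay non-basic once O8 is free.

**Lactone methylene (24 ⇒ 21).** C11=C13 is cut. An α-methylene lactone would not survive the radical, photochemical, ketene, palladium hydride and thermal steps before it, whereas the saturated lactone of 21 is inert to all of them. The forward reaction is a lactone enolate aminomethylation and elimination, done while O8 and O14 are silylated so that no ester competes for the base.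

**Ring expansion (21 ⇒ 20).** C3 and C10 are reconnected: the ten-membered diene becomes the trans-fused bicyclo[6.2.0]dec-9-ene 20. Cutting instead at C1–C2 or at a ring single bond would each demand an end-to-end closure of the ten-membered ring. Here two smaller rings are merged, ring strain pays for the medium ring, and the diene geometry is set by the ring fusion. The forward step must turn both ring bonds inward on conrotation; nothing else in 20 is asked to react.

**Cyclobutene (20 ⇒ 19 ⇒ 18 ⇒ 17 ⇒ 16).** C2–C3 and C1–C10 are cut, so that C1 and C2 arrive as a two-carbon ketene unit on the ring-trans cyclooctene 16; the ketone of 17/18 is the handle for the C1=C2 alkene. A light-driven addition of an alkyne to a C10 ester at C3=C10 would be shorter. There, however, the ring fusion is decided in a short-lived biradical, and the C14 ester would later have to be reduced beside the lactone. A thermal, suprafacial cycloaddition copies the alkene geometry of 16 into the ring fusion. The forward sequence must be regioselective in the enolisation of 18 (toward C1).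

**Eight-membered ring (16 ⇒ 15 ⇒ 14).** The geometry of C3=C10 is inverted (16 ⇒ 15) and the alkene is cut to the diene 14. C3=C10 is the only ring bond remote from the stereotriad, and the trans-fused lactone of 14 pre-organises the two chains. The precursor is a monocyclic lactone with two terminal alkenes. The forward steps are a ring-closing metathesis to a trisubstituted cyclooctene and a sensitised Z→E isomerisation with silver capture.

**C8–C9 (14 ⇒ 13 ⇒ 8 + 12).** This cut separates the three-carbon unit C9–C10–C14 (stannane 12) from the lactone aldehyde 8. It is preferred to C9–C10 or C7–C8 because it creates C8 in a catalyst-controlled allylation and brings in C14 at the alcohol oxidation level. The forward reaction must add to the Re face of the aldehyde, giving the all-syn triad.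

**C7–C8 (8 ⇒ 7 ⇒ 6).** The formyl carbon C8 is removed from the butenolide 6. On the planar butenolide the C6 substituent directs the incoming carbon to the opposite face, which is the trans relationship of the target. A masked formyl radical is chosen over a vinyl group (later ozonolysis) because the C3 vinyl group is already present.

**Butenolide (6 ⇒ 4 ⇒ 2 ⇒ 1).** C7=C11 and the C6–O bond are cut: C11–C12 come from a phosphonoacetate and the C6 oxygen from a catalyst-controlled α-oxygenation of aldehyde 2. Aldehyde 2 is what remains of 1 after cleavage of its trisubstituted alkene. This takes C3–C7, the vinyl group and the C4 stereocentre from the chiral pool in one step.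

**Allyl reagent (12 ⇒ 11 ⇒ 10 ⇒ 9).** The C–Sn, C–Br and O–Si bonds are cut back to the symmetrical diol 9.

## Roads not taken

Alternative 1: The cut is the diene single bond C1–C2, made on the fully functionalised molecule. Forward, the open-chain lactone A1, carrying the C1 vinyl iodide (iodine cis to C9) and the C2 (Z)-vinylstannane, would be cyclised with Pd2(dba)3/AsPh3 to A2, the acetonide of the target (the same structure as 29).
- Merits: the coupling is a known way to close rings across a diene single bond, both alkene geometries are fixed beforehand and transferred with retention, all stereocentres are set on open-chain or lactone intermediates, and only an acetal hydrolysis follows. In precedent and convergence this road is better than the chosen one.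
- Weak points: the most strained ring size must be closed end to end with nothing to pay for the strain, so intermolecular coupling competes even at high dilution. A1 and A2 hold an allylic (in A2 dienylic) acetate that zerovalent palladium can ionise, and an α-methylene lactone that can insert into the vinylpalladium intermediate. The trisubstituted iodoalkene and the (Z)-stannane each need their own stereocontrolled synthesis.
- Comparison: the chosen plan offers a unimolecular, reagent-free, strain-driven ring formation on a substrate that carries only silyl ethers and a saturated lactone, with both alkene geometries taken from one ring fusion. It pays with five steps to build the cyclobutene and with a key step that has not been demonstrated.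

Alternative 2: The cut is C6–C7 with O6 joined to C13, which expands the carbocycle to the 13-membered allylic ether A3 (C6 stannane, C7=C11 alkene). Forward, n-BuLi would exchange tin for lithium and the α-alkoxy carbanion would undergo a [2,3] shift to A4, the ten-membered C6 carbinol with a 2-propenyl unit on C7.
- Merits: one step forms the carbocycle, the C6–C7 bond, both stereocentres and the C11=C13 methylene, so no late α-methylenation is needed; a 13-membered ether is easier to close than a ten-membered carbocycle. In sparing the methylenation it is better than the chosen plan.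
- Weak points: the C6/C7 relationship is decided by the folding of a large ring in the transition state and competes with a [1,2] shift. n-BuLi forbids esters, so three different silyl ethers are needed, and C12 must afterwards be oxidised to the acid beside an allylic alcohol and the diene. A3 already contains the cis,cis-diene, whose construction this road leaves open.
- Comparison: the chosen plan takes C6/C7 from a butenolide addition of reliable sense and takes the diene from the key step itself; it needs two more steps for the lactone methylene.

Key step: step 17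

Remark 1: 1 and 27 are taken as purchasable in high enantiomeric purity.
Remark 2: the E-alkene 16 is planar-chiral, so 16–20 can each be two stereoisomers (the trans-fused adducts differ at both C3 and C10); one is drawn, both give 21, and they are carried on together.

Step 1
Reactants: 1 (S)-3,7-dimethylocta-1,6-diene ((S)-β-citronellene)
Product: 2 (S)-4-methylhex-5-enal
Conditions: O3 (1.0 equiv, Sudan Red 7B end point), CH2Cl2, pyridine (cat.), −78 °C; Me2S, −78 °C → rt
Reagents that add atoms: ozone, [O-][O+]=O
Why: Ozonolysis with reductive work-up; electrophilic ozone attacks the trisubstituted isopropylidene alkene much faster than the vinyl group and the dye end point stops it after one equivalent, so the vinyl group and the methyl-bearing centre (C4 of the target) are untouched.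

Step 2
Reactants: 2 (S)-4-methylhex-5-enal
Product: 4 ethyl (2Z,4S,6S)-6-methyl-4-[(phenylamino)oxy]octa-2,7-dienoate, via α-anilinooxy aldehyde 3 (not isolated)
Conditions: D-proline (20 mol %), PhNO, DMSO, rt; then (PhO)2P(O)CH2CO2Et, NaI, DBU, THF, −20 → 0 °C
Reagents that add atoms: nitrosobenzene, O=Nc1ccccc1; ethyl 2-(diphenoxyphosphoryl)acetate, CCOC(=O)CP(=O)(Oc1ccccc1)Oc1ccccc1
Why: Proline-catalysed α-aminoxylation (O-selective nitroso aldol through the enamine) sets C6; the D-catalyst should give the (S)-α-oxy aldehyde under catalyst control, independent of the remote C4 centre. The labile aldehyde 3 is olefinated in the same flask by a Z-selective Horner–Wadsworth–Emmons reaction of the diaryl phosphonate, which places the ester cis to the C6 oxygen as lactonisation requires.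

Step 3
Reactants: 4 ethyl (2Z,4S,6S)-6-methyl-4-[(phenylamino)oxy]octa-2,7-dienoate
Product: 6 (5S)-5-[(2S)-2-methylbut-3-en-1-yl]furan-2(5H)-one, via hydroxy enoate 5 (not isolated)
Conditions: Cu(OAc)2 (30 mol %), EtOH, rt; then PPTS (cat.), CH2Cl2, rt
Reagents that add atoms: none
Why: Copper-catalysed N–O cleavage frees the C6 hydroxyl without touching either alkene, and the (Z)-γ-hydroxy ester closes to the butenolide by 5-exo-trig transesterification; no bond to C6 is broken.

Step 4
Reactants: 6 (5S)-5-[(2S)-2-methylbut-3-en-1-yl]furan-2(5H)-one
Product: 7 (4R,5S)-4-(1,3-dioxolan-2-yl)-5-[(2S)-2-methylbut-3-en-1-yl]oxolan-2-one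
Conditions: 1,3-dioxolane (solvent), Ph2CO (10 mol %), hν (medium-pressure Hg lamp, Pyrex), rt, degassed
Reagents that add atoms: 1,3-dioxolane, C1COCO1
Why: Sensitised radical conjugate addition (Giese type): triplet benzophenone abstracts the acetal hydrogen and the nucleophilic 1,3-dioxolan-2-yl radical adds to C7 of the butenolide on the face away from the C6 side chain, setting C7 trans to C6. The electron-rich vinyl group is a poor acceptor for this radical, and the lactone α-radical is quenched by the solvent.

Step 5
Reactants: 7 (4R,5S)-4-(1,3-dioxolan-2-yl)-5-[(2S)-2-methylbut-3-en-1-yl]oxolan-2-one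
Product: 8 (2S,3R)-2-[(2S)-2-methylbut-3-en-1-yl]-5-oxooxolane-3-carbaldehyde
Conditions: 1 M HCl, THF, rt
Reagents that add atoms: water, O
Why: Acid-catalysed acetal hydrolysis; lactone and alkene are inert, and any enolisation at C7 returns the more stable trans-disubstituted lactone.

Step 6
Reactants: 9 2-methylidenepropane-1,3-diol
Product: 10 2-({[tert-butyl(dimethyl)silyl]oxy}methyl)prop-2-en-1-ol
Conditions: NaH (1.0 equiv), THF, 0 °C; TBSCl, rt
Reagents that add atoms: tert-butyldimethylsilyl chloride, CC(C)(C)[Si](C)(C)Cl
Why: Monosilylation of a symmetrical diol through its sparingly soluble monosodium alkoxide, which reacts once.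

Step 7
Reactants: 10 2-({[tert-butyl(dimethyl)silyl]oxy}methyl)prop-2-en-1-ol
Product: 11 {[2-(bromomethyl)prop-2-en-1-yl]oxy}(tert-butyl)dimethylsilane
Conditions: CBr4, PPh3, CH2Cl2, 0 °C
Reagents that add atoms: carbon tetrabromide, BrC(Br)(Br)Br
Why: Appel bromination of a primary allylic alcohol under neutral conditions that leave the silyl ether alone.

Step 8
Reactants: 11 {[2-(bromomethyl)prop-2-en-1-yl]oxy}(tert-butyl)dimethylsilane
Product: 12 tert-butyl(dimethyl)({2-[(tributylstannyl)methyl]prop-2-en-1-yl}oxy)silane
Conditions: Bu3SnH, LiN(iPr)2, THF, 0 °C; then 11, −78 → 0 °C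
Reagents that add atoms: tributyltin hydride, CCCC[SnH](CCCC)CCCC
Why: Nucleophilic substitution of the allylic bromide by Bu3SnLi; direct and allylic attack give the same product because the two CH2 termini of this 2-substituted allyl unit are equivalent.

Step 9
Reactants: 8 (2S,3R)-2-[(2S)-2-methylbut-3-en-1-yl]-5-oxooxolane-3-carbaldehyde; 12 tert-butyl(dimethyl)({2-[(tributylstannyl)methyl]prop-2-en-1-yl}oxy)silane
Product: 13 (4S,5S)-4-[(1R)-3-({[tert-butyl(dimethyl)silyl]oxy}methyl)-1-hydroxybut-3-en-1-yl]-5-[(2S)-2-methylbut-3-en-1-yl]oxolan-2-one
Conditions: (R)-BINOL (20 mol %), Ti(OiPr)4 (10 mol %), 4 Å MS, CH2Cl2, −20 °C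
Reagents that add atoms: none
Why: Keck allylation: the BINOL–titanium Lewis acid activates the aldehyde and the 2-substituted allylstannane adds through an open transition state. The (R)-ligand should direct attack to the Re face, the face Felkin–Anh control also favours (attack anti to C7–C6), so catalyst and substrate are matched and C8 is set (R), syn to C11. The aldehyde reacts in preference to the lactone, and C14 enters at the alcohol level, so no ester has to be reduced beside the lactone.

Step 10
Reactants: 13 (4S,5S)-4-[(1R)-3-({[tert-butyl(dimethyl)silyl]oxy}methyl)-1-hydroxybut-3-en-1-yl]-5-[(2S)-2-methylbut-3-en-1-yl]oxolan-2-one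
Product: 14 (4R,5S)-4-[(1R)-1-{[tert-butyl(dimethyl)silyl]oxy}-3-({[tert-butyl(dimethyl)silyl]oxy}methyl)but-3-en-1-yl]-5-[(2S)-2-methylbut-3-en-1-yl]oxolan-2-one
Conditions: TBSOTf, 2,6-lutidine, CH2Cl2, −78 → 0 °C
Reagents that add atoms: tert-butyldimethylsilyl triflate, CC(C)(C)[Si](C)(C)OS(=O)(=O)C(F)(F)F
Why: Silylation of the hindered secondary alcohol with the silyl triflate; capping O8 at once prevents lactone migration from O6 to O8 and protects it from acylation in step 13.

Step 11
Reactants: 14 (4R,5S)-4-[(1R)-1-{[tert-butyl(dimethyl)silyl]oxy}-3-({[tert-butyl(dimethyl)silyl]oxy}methyl)but-3-en-1-yl]-5-[(2S)-2-methylbut-3-en-1-yl]oxolan-2-one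
Product: 15 cis-cyclooctene lactone (lactone trans-fused at C6–C7 to the cyclooctene C3=C10 with C4 and C9 cis; 4-methyl, 8-OTBS, 10-CH2OTBS)
Conditions: second-generation Grubbs catalyst (H2IMes)(PCy3)Cl2Ru=CHPh (10 mol %), toluene (2 mM), 80 °C
Reagents that add atoms: none
Why: Ring-closing metathesis: the catalyst loads on the monosubstituted C3 vinyl group and closes onto the 1,1-disubstituted C10 alkene. The trans-fused lactone holds C5 and C8 gauche so the chains are pre-organised, an eight-membered ring can hold only the ring-cis alkene, and loss of ethene drives the reaction. Trisubstituted cyclooctenes trans-fused to a five-membered ring are known products of this reaction.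

Step 12
Reactants: 15 cis-cyclooctene lactone
Product: 16 trans-cyclooctene lactone (as 15 but C4 and C9 trans on C3=C10)
Conditions: hν (254 nm), methyl benzoate (sensitiser), Et2O/hexane, flow through AgNO3 on SiO2; release with aq. NaCl
Reagents that add atoms: none
Why: Singlet-sensitised Z→E photoisomerisation of the only alkene; only the strained E isomer binds Ag+ and is removed from the irradiated stream, which drives the otherwise unfavourable photostationary state forward. No stereocentre is touched.

Step 13
Reactants: 16 trans-cyclooctene lactone
Product: 17 trans-fused dichlorocyclobutanone (ring C3–C2(=O)–C1Cl2–C10; H3 and C9 on one face, C4 and C14 on the other)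
Conditions: Cl2CHCOCl, Et3N (slow addition), pentane/Et2O, 0 °C → rt
Reagents that add atoms: dichloroacetyl chloride, ClC(Cl)C(Cl)=O
Why: Thermal ketene–alkene [2+2] cycloaddition of dichloroketene made in situ, a reaction known to be suprafacial on cis- and trans-cyclooctene alike; the E geometry of C3=C10 is therefore copied into the trans ring fusion, and strain makes 16 far more reactive than an unstrained trisubstituted alkene. The carbonyl carbon should bond to the less substituted C3; the reverse orientation gives a ketone that can enolise only toward C2 and also leads to 20.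

Step 14
Reactants: 17 trans-fused dichlorocyclobutanone
Product: 18 trans-fused cyclobutanone (C2=O, C1H2)
Conditions: Zn–Cu couple, NH4Cl, MeOH, rt
Reagents that add atoms: none
Why: Reductive dechlorination of the α,α-dichloroketone through zinc enolates that are protonated in situ; the near-neutral medium spares the silyl ethers and the lactone and should not epimerise C3.

Step 15
Reactants: 18 trans-fused cyclobutanone
Product: 19 trans-fused cyclobutenyl triflate (C1=C2–OTf)
Conditions: KN(SiMe3)2 (1.1 equiv), THF, −78 °C; PhNTf2, −78 → −20 °C
Reagents that add atoms: N-phenylbis(trifluoromethanesulfonimide), O=S(=O)(N(c1ccccc1)S(=O)(=O)C(F)(F)F)C(F)(F)F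
Why: Kinetic enolate formation and O-sulfonylation: the bulky amide should take a proton from the C1 methylene and not from the C3 methine at the ring fusion, and the cyclobutanone is several pKa units more acidic than the lactone, so one equivalent of base leaves C11 alone.

Step 16
Reactants: 19 trans-fused cyclobutenyl triflate
Product: 20 trans-fused bicyclo[6.2.0]dec-9-ene lactone (cyclobutene C3–C2=C1–C10; 8-OTBS, 14-OTBS)
Conditions: Pd(OAc)2 (5 mol %), PPh3 (10 mol %), HCO2H, Et3N, DMF, rt → 40 °C
Reagents that add atoms: none
Why: Palladium-catalysed formate reduction of an enol triflate (oxidative addition to zerovalent palladium, formate exchange, loss of CO2, C–H reductive elimination) gives the C1=C2 cyclobutene under conditions mild enough for the strained ring. If some ring opening occurs already here, the dienyl triflate or diene formed leads to the same 21.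

Step 17
Reactants: 20 trans-fused bicyclo[6.2.0]dec-9-ene lactone
Product: 21 ten-membered ring-cis,cis-diene lactone (C10=C1–C2=C3; 8-OTBS, 14-OTBS)
Conditions: toluene (5 mM), BHT (cat.), base-washed sealed tube, Ar, 110 °C
Reagents that add atoms: none
Why: Proposed new method: a thermal 4π-electron conrotatory ring opening in which the C3–C10 σ bond breaks and, with the C1=C2 π pair, becomes the C1=C10 and C2=C3 π bonds while C1–C2 becomes the diene single bond; the closest known reaction type is the thermal opening of cis-fused bicyclo[n.2.0]alkenes to cyclic 1,3-dienes used as a two-carbon ring expansion, and what is new is a trans-fused member with quaternary C10. The ten-membered ring is not closed by a cyclisation: it arises by scission of the bond shared by the four- and eight-membered rings, so no end-to-end closure and no high dilution are involved, and the strain of the cyclobutene and of its trans fusion is released. No stereocentre is created; C3 and C10 become trigonal, so both trans-fused diastereomers of 20 converge on 21, and C4, C6, C7 and C8 are spectators. The selectivity needed is torquoselectivity: with a trans fusion, orbital symmetry allows either both ring bonds inward (ring-cis,cis) or both outward (ring-trans,trans), and the six-atom C4–C9 bridge, stiffened by the trans-fused lactone, can follow the outward path only into a doubly trans ten-membered diene, so the inward mode, which leaves C14 and H3 outside, is expected. The usual electronic preference for outward rotation is small here because quaternary C10 must turn a carbon inward in either mode, leaving only the C4-versus-H choice at C3 to be overridden by ring strain. Dilute solution, base-washed glass and a radical inhibitor are meant to exclude acid- or radical-induced isomerisation of 21.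

Step 18
Reactants: 21 ten-membered ring-cis,cis-diene lactone
Product: 22 C11-(dimethylaminomethyl) lactone (C11 epimers)
Conditions: LiN(iPr)2, THF, −78 °C; CH2=NMe2+ I−, −78 °C → rt
Reagents that add atoms: dimethyl(methylidene)ammonium iodide, C=[N+](C)C.[I-]
Why: Mannich reaction of the lactone lithium enolate (C11) with the preformed iminium salt; C7 carries no leaving group, the silyl ethers and the diene are inert, and the C11 configuration is irrelevant because the centre becomes trigonal in step 19.

Step 19
Reactants: 22 C11-(dimethylaminomethyl) lactone
Product: 24 α-methylene lactone bis-silyl ether, via ammonium iodide 23 (not isolated)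
Conditions: MeI, MeOH, rt; then NaHCO3 (aq), EtOAc, rt
Reagents that add atoms: none
Why: N-Methylation makes trimethylamine a leaving group and mild base then effects β-elimination (E1cB through the lactone enolate) to the exocyclic C11=C13 alkene.

Step 20
Reactants: 24 α-methylene lactone bis-silyl ether
Product: 25 8,14-diol
Conditions: HF·pyridine, pyridine, THF, 0 °C → rt
Reagents that add atoms: none
Why: Fluoride-driven cleavage of both silyl ethers under buffered, non-basic conditions that the α-methylene lactone and the diene tolerate and that should not promote lactone migration to the freed O8.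

Step 21
Reactants: 25 8,14-diol
Product: 26 14-acetate with free 8-hydroxyl
Conditions: AcCl (1.1 equiv), 2,4,6-collidine, CH2Cl2, −78 °C
Reagents that add atoms: acetyl chloride, CC(Cl)=O
Why: Chemoselective acylation: at low temperature with a hindered base the primary allylic C14 hydroxyl should be acetylated much faster than the secondary C8 hydroxyl flanked by C7 and C9.

Step 22
Reactants: 26 14-acetate with free 8-hydroxyl; 27 (S)-2,2,4-trimethyl-1,3-dioxolane-4-carboxylic acid
Product: 29 acetonide of the target, via mixed anhydride 28 (not isolated)
Conditions: 27, 2,4,6-Cl3C6H2COCl, Et3N, toluene, rt; then 26, DMAP, toluene, rt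
Reagents that add atoms: none
Why: Yamaguchi esterification: the acid is activated as the mixed anhydride and transferred by DMAP to the only free hydroxyl, O8. The acid has no α-hydrogen, so its quaternary centre cannot epimerise, and C8 keeps its configuration because the C8–O bond is not broken.

Step 23
Reactants: 29 acetonide of the target
Product: 30 CNP0347302.1
Conditions: AcOH/H2O (4:1), 40 °C
Reagents that add atoms: none
Why: Acid-catalysed hydrolysis of the isopropylidene acetal; aqueous acetic acid is mild enough for the α-methylene lactone and the diene, makes any reversible ionisation of the allylic acetate degenerate, and contains no base that could shift acyl groups onto the liberated diol.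

## Compound list

In 15–26 and 29, C4, C6, C7 and C8 are configured as in the target.

1 | (S)-3,7-dimethylocta-1,6-diene ((S)-β-citronellene) | C=C[C@@H](C)CCC=C(C)C | starting material
2 | (S)-4-methylhex-5-enal | C=C[C@@H](C)CCC=O | intermediate
3 | (2S,4S)-4-methyl-2-[(phenylamino)oxy]hex-5-enal | C=C[C@@H](C)C[C@H](ONc1ccccc1)C=O | intermediate (not isolated)
4 | ethyl (2Z,4S,6S)-6-methyl-4-[(phenylamino)oxy]octa-2,7-dienoate | C=C[C@@H](C)C[C@H](ONc1ccccc1)/C=C\C(=O)OCC | intermediate
5 | ethyl (2Z,4S,6S)-4-hydroxy-6-methylocta-2,7-dienoate | C=C[C@@H](C)C[C@H](O)/C=C\C(=O)OCC | intermediate (not isolated)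
6 | (5S)-5-[(2S)-2-methylbut-3-en-1-yl]furan-2(5H)-one | O=C1C=C[C@H](C[C@H](C)C=C)O1 | intermediate
7 | (4R,5S)-4-(1,3-dioxolan-2-yl)-5-[(2S)-2-methylbut-3-en-1-yl]oxolan-2-one | O=C1C[C@@H](C2OCCO2)[C@H](C[C@H](C)C=C)O1 | intermediate
8 | (2S,3R)-2-[(2S)-2-methylbut-3-en-1-yl]-5-oxooxolane-3-carbaldehyde | O=C1C[C@@H](C=O)[C@H](C[C@H](C)C=C)O1 | intermediate
9 | 2-methylidenepropane-1,3-diol | C=C(CO)CO | starting material
10 | 2-({[tert-butyl(dimethyl)silyl]oxy}methyl)prop-2-en-1-ol | C=C(CO)CO[Si](C)(C)C(C)(C)C | intermediate
11 | {[2-(bromomethyl)prop-2-en-1-yl]oxy}(tert-butyl)dimethylsilane | C=C(CBr)CO[Si](C)(C)C(C)(C)C | intermediate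
12 | tert-butyl(dimethyl)({2-[(tributylstannyl)methyl]prop-2-en-1-yl}oxy)silane | C=C(C[Sn](CCCC)(CCCC)CCCC)CO[Si](C)(C)C(C)(C)C | intermediate
13 | (4S,5S)-4-[(1R)-3-({[tert-butyl(dimethyl)silyl]oxy}methyl)-1-hydroxybut-3-en-1-yl]-5-[(2S)-2-methylbut-3-en-1-yl]oxolan-2-one | O=C1C[C@@H]([C@H](O)CC(=C)CO[Si](C)(C)C(C)(C)C)[C@H](C[C@H](C)C=C)O1 | intermediate
14 | (4R,5S)-4-[(1R)-1-{[tert-butyl(dimethyl)silyl]oxy}-3-({[tert-butyl(dimethyl)silyl]oxy}methyl)but-3-en-1-yl]-5-[(2S)-2-methylbut-3-en-1-yl]oxolan-2-one | O=C1C[C@@H]([C@H](O[Si](C)(C)C(C)(C)C)CC(=C)CO[Si](C)(C)C(C)(C)C)[C@H](C[C@H](C)C=C)O1 | intermediate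
15 | cis-cyclooctene lactone: γ-lactone C12(=O)–O–C6 trans-fused at C6–C7 to the cyclooctene C3=C10 (C4 and C9 cis); 4-methyl, 8-OTBS, 10-CH2OTBS | C1C(=O)O[C@H]2C[C@H](C)/C=C(/CO[Si](C)(C)C(C)(C)C)C[C@@H](O[Si](C)(C)C(C)(C)C)[C@H]12 | intermediate
16 | trans-cyclooctene lactone: as 15 with C4 and C9 trans on C3=C10 | C1C(=O)O[C@H]2C[C@H](C)/C=C(\CO[Si](C)(C)C(C)(C)C)C[C@@H](O[Si](C)(C)C(C)(C)C)[C@H]12 | intermediate
17 | trans-fused dichlorocyclobutanone: C3–C2(=O)–C1Cl2–C10 across C3/C10 of 16 (one trans diastereomer drawn) | C1C(=O)O[C@H]2C[C@H](C)[C@H]3C(=O)C(Cl)(Cl)[C@]3(CO[Si](C)(C)C(C)(C)C)C[C@@H](O[Si](C)(C)C(C)(C)C)[C@H]12 | intermediate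
18 | trans-fused cyclobutanone (C2=O, C1H2) | C1C(=O)O[C@H]2C[C@H](C)[C@H]3C(=O)C[C@]3(CO[Si](C)(C)C(C)(C)C)C[C@@H](O[Si](C)(C)C(C)(C)C)[C@H]12 | intermediate
19 | trans-fused cyclobutenyl triflate (C1=C2–OTf) | C1C(=O)O[C@H]2C[C@H](C)[C@H]3C(OS(=O)(=O)C(F)(F)F)=C[C@]3(CO[Si](C)(C)C(C)(C)C)C[C@@H](O[Si](C)(C)C(C)(C)C)[C@H]12 | intermediate
20 | trans-fused bicyclo[6.2.0]dec-9-ene lactone (cyclobutene C3–C2=C1–C10, quaternary C10 bearing C14H2OTBS; 8-OTBS) | C1C(=O)O[C@H]2C[C@H](C)[C@H]3C=C[C@]3(CO[Si](C)(C)C(C)(C)C)C[C@@H](O[Si](C)(C)C(C)(C)C)[C@H]12 | intermediate
21 | ten-membered ring-cis,cis-diene lactone (1(10)E,2Z; 8-OTBS, 14-OTBS) | C1C(=O)O[C@H]2C[C@H](C)/C=C\C=C(\CO[Si](C)(C)C(C)(C)C)C[C@@H](O[Si](C)(C)C(C)(C)C)[C@H]12 | intermediate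
22 | C11-(dimethylaminomethyl) derivative of 21 (C11 epimers) | CN(C)CC1C(=O)O[C@H]2C[C@H](C)/C=C\C=C(\CO[Si](C)(C)C(C)(C)C)C[C@@H](O[Si](C)(C)C(C)(C)C)[C@H]12 | intermediate
23 | C11-(trimethylammoniomethyl) lactone iodide | C[N+](C)(C)CC1C(=O)O[C@H]2C[C@H](C)/C=C\C=C(\CO[Si](C)(C)C(C)(C)C)C[C@@H](O[Si](C)(C)C(C)(C)C)[C@H]12.[I-] | intermediate (not isolated)
24 | α-methylene lactone, 8,14-bis-TBS ether | C=C1C(=O)O[C@H]2C[C@H](C)/C=C\C=C(\CO[Si](C)(C)C(C)(C)C)C[C@@H](O[Si](C)(C)C(C)(C)C)[C@H]12 | intermediate
25 | α-methylene lactone 8,14-diol | C=C1C(=O)O[C@H]2C[C@H](C)/C=C\C=C(\CO)C[C@@H](O)[C@H]12 | intermediate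
26 | α-methylene lactone 14-acetate with free 8-hydroxyl | C=C1C(=O)O[C@H]2C[C@H](C)/C=C\C=C(\COC(C)=O)C[C@@H](O)[C@H]12 | intermediate
27 | (S)-2,2,4-trimethyl-1,3-dioxolane-4-carboxylic acid | OC(=O)[C@@]1(C)OC(C)(C)OC1 | starting material
28 | (S)-2,2,4-trimethyl-1,3-dioxolane-4-carboxylic 2,4,6-trichlorobenzoic anhydride | O=C(OC(=O)[C@@]1(C)OC(C)(C)OC1)c1c(Cl)cc(Cl)cc1Cl | intermediate (not isolated)
29 | acetonide of the target (8-O-[(S)-2,2,4-trimethyl-1,3-dioxolane-4-carbonyl], 14-O-acetyl) | C=C1C(=O)O[C@H]2C[C@H](C)/C=C\C=C(\COC(C)=O)C[C@@H](OC(=O)[C@@]3(C)OC(C)(C)OC3)[C@H]12 | intermediate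
30 | CNP0347302.1 | C=C1C(=O)O[C@H]2C[C@H](C)/C=C\C=C(\COC(C)=O)C[C@@H](OC(=O)[C@@](C)(O)CO)[C@H]12 | target

## Step count and least certain steps

Total: 23 steps. Longest linear sequence: 20 steps (1–5 and 9–23); the stannane 12 takes steps 6–8.

**Step 17 (key step, Proposed new method).** The ring bonds may rotate outward instead of inward, or the σ bond may break stepwise, so that a ring-trans alkene results; the temperature required may also bring on 1,5-hydrogen shifts in the product. The cause is that inward rotation of C4 at C3 is electronically disfavoured and its contest with the ring constraint is untested for this ring system.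

**Step 12.** Conversion may stall, because the photostationary state lies on the Z side and a hindered trisubstituted E-alkene may be captured only weakly by silver, so that it reverts before it is removed.

**Step 15.** Deprotonation may compete at the C3 methine, which would give the regioisomeric enol triflate and could scramble the ring fusion; C1 is flanked by the quaternary C10, so the usual CH2-over-CH preference may be eroded. Fallback, from 17 back to 19, in which the chlorine fixes the enolate position:
- One equivalent of Zn–Cu/NH4Cl at 0 °C gives the monochloroketone F1.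
- Zn/Me3SiCl in THF reduces the remaining C–Cl bond and traps the zinc enolate as the silyl enol ether F2 (C1=C2–OSiMe3).
- CsF/PhNTf2 in DME converts F2 into 19.

**Step 9.** Facial selectivity may erode and turnover may be slow with an α-branched aldehyde, the dipole of the β-oxygen on C6 opposing the Felkin preference; the titanium alkoxide might also move the lactone to O8. Fallback, from 8 and 11 back to 13:
- A Barbier allylation with 11 and In powder in THF/H2O gives 13 together with the C8 epimer F3, which is separated.
- F3 is inverted by a Mitsunobu reaction (ClCH2CO2H, PPh3, DIAD) to the chloroacetate F4.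
- Thiourea/NaHCO3 in EtOH cleaves F4 to 13.

## Further compounds

F1 | step 15 | trans-fused monochlorocyclobutanone (C1 epimers) | C1C(=O)O[C@H]2C[C@H](C)[C@H]3C(=O)C(Cl)[C@]3(CO[Si](C)(C)C(C)(C)C)C[C@@H](O[Si](C)(C)C(C)(C)C)[C@H]12
F2 | step 15 | trans-fused 2-(trimethylsilyloxy)cyclobutene (C1=C2) | C1C(=O)O[C@H]2C[C@H](C)[C@H]3C(O[Si](C)(C)C)=C[C@]3(CO[Si](C)(C)C(C)(C)C)C[C@@H](O[Si](C)(C)C(C)(C)C)[C@H]12
F3 | step 9 | C8 epimer of 13 | O=C1C[C@@H]([C@@H](O)CC(=C)CO[Si](C)(C)C(C)(C)C)[C@H](C[C@H](C)C=C)O1
F4 | step 9 | chloroacetate of 13 | O=C1C[C@@H]([C@H](OC(=O)CCl)CC(=C)CO[Si](C)(C)C(C)(C)C)[C@H](C[C@H](C)C=C)O1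
A1 | alternative 1 | open-chain lactone with C1 vinyl iodide and C2 (Z)-vinylstannane | C=C1C(=O)O[C@@H](C[C@H](C)/C=C\[Sn](CCCC)(CCCC)CCCC)[C@@H]1[C@H](OC(=O)[C@@]2(C)OC(C)(C)OC2)C/C(COC(C)=O)=C\I
A2 | alternative 1 | acetonide of the target | C=C1C(=O)O[C@H]2C[C@H](C)/C=C\C=C(\COC(C)=O)C[C@@H](OC(=O)[C@@]3(C)OC(C)(C)OC3)[C@H]12
A3 | alternative 2 | 13-membered allylic ether with C6 stannane (C6 configuration and C7=C11 geometry as drawn are assumed) | CCCC[Sn](CCCC)(CCCC)[C@H]1C[C@H](C)/C=C\C=C(\CO[Si](c2ccccc2)(c2ccccc2)C(C)(C)C)C[C@@H](O[Si](C)(C)C(C)(C)C)/C=C(/CO[Si](CC)(CC)CC)CO1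
A4 | alternative 2 | ten-membered C6 carbinol with 2-propenyl unit on C7 | O[C@H]1C[C@H](C)/C=C\C=C(\CO[Si](c2ccccc2)(c3ccccc3)C(C)(C)C)C[C@@H](O[Si](C)(C)C(C)(C)C)[C@@H]1C(=C)CO[Si](CC)(CC)CC
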